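Slowness hid the end of these flasks from me: at 19 °C the dusk run was still gaining product at its last reading, so I went to the hot runs to see where a flask stops.

| flask | substrate | reagent | temperature | remark | time |
|---|---|---|---|---|---|
| summer | 0.36 M | 0.80 M | 19 °C | run made earlier |  |
| dawn | 1.3 M | 0.80 M | 49 °C | run made earlier |  |
| dusk | 2.7 M | 0.80 M | 19 °C | run made earlier |  |
| midnight | 0.80 M | 0.88 M | 49 °C | run made earlier |  |
| eta | 3.0 M | 0.250 M | 60 °C |  | 20 h |
| theta | 0.80 M | 3.00 M | 20 °C |  | 20 h |
| delta | 0.80 M | 0.800 M | 20 °C |  | 20 h |
| zeta | 0.50 M | 3.00 M | 5 °C |  | 20 h |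

- summer (time / h: product / %, substrate / %): 1.33: 0.6, 88.8; 4.00: 4.8, 72.1; 6.00: 8.2, 64.0; 10.0: 15.0, 52.2; 15.0: 22.3, 41.8
- dawn (time / h: product / %, substrate / %): 0.333: 6.9, 75.7; 1.00: 14.4, 59.5; 1.33: 16.1, 55.4; 2.50: 18.1, 50.6; 4.00: 18.9, 48.3
- dusk (time / h: product / %, substrate / %): 1.00: 0.3, 92.0; 2.00: 1.0, 87.6; 4.00: 3.4, 81.3; 8.00: 7.3, 76.0; 15.0: 11.1, 73.6
- midnight (time / h: product / %, substrate / %): 0.250: 6.0, 76.6; 0.500: 11.4, 62.9; 1.00: 17.4, 48.6; 2.00: 23.2, 35.9; 4.00: 26.4, 26.7

(scatter of a reading: 0.3 percentage points)

- steps that have been proposed: substrate + reagent -> intermediate; intermediate <-> product; 2 reagent -> homo dimer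

* the flasks by amount of product, in percent of the substrate charged, highest first, at 20 h (eta / theta / delta / zeta)
* the amount of product, in percent of the substrate charged of the flask you put first, at 20 h
* the amount of product, in percent of the substrate charged of the flask you put last, at 20 h

Dawn and midnight look alike, both at 49 °C with 0.80 M and 0.88 M of reagent, but they took 1.3 M and 0.80 M of substrate, and at 4.00 h dawn stood at 18.9% product and midnight at 26.4%. I counted the substrate lost as intermediate plus product. Of that lost substrate, at that reading, dawn held 36.6% as product and midnight 36.0%; I call this the product share φ. In dawn it already stood at 36.6% at 2.50 h, while substrate was still falling, so I treated intermediate and product as being in quasi-equilibrium. The gap between the two runs then lay in the substrate lost, 51.7% against 73.3%, and the reagent charged per substrate stood at 0.615 against 1.10.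

Eta carries reagent as its limiting reagent, 0.250 M against 3.0 M of substrate. At the pace of dawn's first reading, that much substrate would halve the reagent in 0.221 h, short against 20 h. So I let each reagent turn one substrate, which gives an estimate y of eta's product, in percent of the substrate charged:

y = φ · c_B / c_A = 3.05%

Here c_B and c_A are the charges of reagent and substrate. Dusk's share, 42.0% and still rising, lay above φ, so the share seemed to fall with heat, and at 60 °C I expected eta somewhat lower.

The forecast gave theta > delta > zeta > eta, with 44% for theta and 2.7% for eta, below my estimate, holding that “heat speeds everything, but equilibrium shifts away from product”.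

The flasks gave theta > delta > zeta > eta, with 41.7% for theta and 2.69% for eta.

    substrate + reagent → intermediate (k = 0.130 M⁻¹ h⁻¹, Ea = 66.0 kJ mol⁻¹)
    intermediate ⇌ product (K = 0.930, k = 0.110 h⁻¹, Ea = 96.0 kJ mol⁻¹, ΔH = −13.0 kJ mol⁻¹)
    2 reagent → homo dimer (k = 0.0390 M⁻¹ h⁻¹, Ea = 60.0 kJ mol⁻¹)
    (constants at 20 °C)

Eta stopped with 0% of its own reagent left, and its product at 200 h is no different. Holding reagent at its charge would have given 32.9% instead of 2.69%, the largest single effect on eta. The neighbour of eta with 0.75 M of substrate has the estimate φ · c_B / c_A = 12.2%; computed, it gives 10.1% product, with 0% of its reagent left.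

All runs were computed with constants of no real substance; noise was put on by code.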